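**Route outline**

- Cuts: the two aryl O–Si bonds last; before them, in one operation, the O1–C2 bond of the tetrahydrofuran and the C2'–C3' single bond of the diene. This leads back to an (E)-alkenyl boronate on the isocoumarin and an (E)-iodovinyl trans-epoxide carrying the free C5 hydroxyl.
- Enabling feature: in the tetrahydrofuran (O1, C2–C5), C2 is bonded to O1, to the C1'=C2'–C3'=C4' diene and to the carbinol carbon C3. An allylic C–O bond next to a hydroxyl is what a vinyl epoxide leaves behind when opened through π-allylpalladium, and the same zerovalent palladium can make C2'–C3'.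
- Aromatic half, forward: the benzene ring is bought; the pyranone ring is annulated onto it (C4–C4a, then O2–C3) by carboxylate-directed C–H functionalisation with a sulfoxonium ylide, and the C3 acetal becomes the aldehyde and then the E-alkenyl boronate.
- Aliphatic half, forward: the chain grows from (R)-pent-4-yn-2-ol to an E-allylic alcohol, which is epoxidised (a temporary ring) and extended to the E-alkenyl iodide.
- Union: one palladium catalyst joins the halves at C2'–C3' and then closes the tetrahydrofuran as the epoxide opens; desilylation of the phenols ends the route.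
- Stereochemistry: C5 (R) is bought; C3 and C2 come from the Sharpless epoxidation with L-(+)-diethyl tartrate; C3 is never touched and C2 is carried over with net retention, giving the all-cis 2S,3S,5R ring; both E alkenes come from chromium-mediated olefinations.

Key step: step 13

Remark: locants are O1, C2–C5 for the tetrahydrofuran, C1'–C4' for the diene counted from C2, and C1–C8a for the isocoumarin; the aryl triisopropylsilyl ethers are assumed to tolerate the buffered trifluoroethanol medium of the annulation.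

**Route**

Step 1
Reactants: 1 5-chloro-2,4-dihydroxybenzoic acid
Product: 3 5-chloro-2,4-bis(triisopropylsilyloxy)benzoic acid, via triisopropylsilyl ester 2 (not isolated)
Conditions: iPr3SiOTf (3.3 equiv), 2,6-lutidine, CH2Cl2, 0 → 23 °C; then AcOH/THF/H2O (3:1:1), 23–40 °C
Reagents that add atoms: triisopropylsilyl trifluoromethanesulfonate, CC(C)[Si](C(C)C)(C(C)C)OS(=O)(=O)C(F)(F)F
Why: Exhaustive silylation followed by selective hydrolysis, in which the silyl ester (carboxylate leaving group on silicon) should hydrolyse far faster in buffered aqueous acid than the two aryl silyl ethers.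

Step 2
Reactants: 4 ethyl diethoxyacetate; 5 trimethylsulfoxonium iodide
Product: 7 1-[dimethyl(oxo)-λ6-sulfanylidene]-3,3-diethoxypropan-2-one, via dimethylsulfoxonium methylide 6 (not isolated)
Conditions: 5 (3 equiv), KOtBu (3 equiv), THF, 65 °C; then 4, 0 → 23 °C
Reagents that add atoms: none
Why: Acylation of the Corey–Chaykovsky methylide by a non-enolisable ester gives the stabilised β-keto sulfoxonium ylide, and the acetal is inert to the base.

Step 3
Reactants: 3 5-chloro-2,4-bis(triisopropylsilyloxy)benzoic acid; 7 1-[dimethyl(oxo)-λ6-sulfanylidene]-3,3-diethoxypropan-2-one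
Product: 9 5-chloro-3-(diethoxymethyl)-6,8-bis(triisopropylsilyloxy)-1H-isochromen-1-one, via keto acid 8 (not isolated)
Conditions: [Cp*RhCl2]2 (2.5 mol %), NaOAc (0.5 equiv), CF3CH2OH, 60 °C, N2
Reagents that add atoms: none
Why: Carboxylate-directed C–H activation/annulation with a sulfoxonium ylide as carbene surrogate, in which trivalent rhodium metalates the only free ortho C–H (between carboxyl and chlorine), carbene insertion with loss of dimethyl sulfoxide forms C4–C4a, and cyclodehydration of the acid onto the ketone forms O2–C3 without an external oxidant.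

Step 4
Reactants: 9 5-chloro-3-(diethoxymethyl)-6,8-bis(triisopropylsilyloxy)-1H-isochromen-1-one
Product: 10 5-chloro-1-oxo-6,8-bis(triisopropylsilyloxy)-1H-isochromene-3-carbaldehyde
Conditions: 1 M aq. HCl, THF, 40 °C
Reagents that add atoms: water, O
Why: Acid-catalysed acetal hydrolysis, which the aryl triisopropylsilyl ethers and the enol lactone should tolerate in dilute aqueous acid.

Step 5
Reactants: 10 5-chloro-1-oxo-6,8-bis(triisopropylsilyloxy)-1H-isochromene-3-carbaldehyde
Product: 11 (E)-5-chloro-3-[2-(4,4,5,5-tetramethyl-1,3,2-dioxaborolan-2-yl)vinyl]-6,8-bis(triisopropylsilyloxy)-1H-isochromen-1-one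
Conditions: CrCl2 (8 equiv), Cl2CHBpin (2 equiv), LiI (4 equiv), THF, 23 °C
Reagents that add atoms: 2-(dichloromethyl)-4,4,5,5-tetramethyl-1,3,2-dioxaborolane, ClC(Cl)B1OC(C)(C)C(C)(C)O1
Why: Takai–Utimoto boryl-olefination, in which the gem-dichromium species made from the dihalomethylboronate by divalent chromium adds to the aldehyde and eliminates to the E-alkenyl boronate while lactone, aryl chloride and silyl ethers are left alone.

Step 6
Reactants: 12 (R)-pent-4-yn-2-ol
Product: 13 (R)-triethyl(pent-4-yn-2-yloxy)silane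
Conditions: Et3SiCl, imidazole, CH2Cl2, 0 °C
Reagents that add atoms: chlorotriethylsilane, CC[Si](Cl)(CC)CC
Why: Standard silylation of a secondary alcohol, which masks the C5 hydroxyl for the acetylide, hydride and oxidation chemistry that follows.

Step 7
Reactants: 13 (R)-triethyl(pent-4-yn-2-yloxy)silane
Product: 15 (R)-5-(triethylsilyloxy)hex-2-yn-1-ol, via lithium acetylide 14 (not isolated)
Conditions: n-BuLi, THF, −78 °C; (CH2O)n, −78 → 23 °C; aq. NH4Cl
Reagents that add atoms: paraformaldehyde (as formaldehyde), C=O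
Why: Hydroxymethylation of a lithium acetylide with formaldehyde, a routine one-carbon homologation to the propargylic alcohol.

Step 8
Reactants: 15 (R)-5-(triethylsilyloxy)hex-2-yn-1-ol
Product: 16 (R,E)-5-(triethylsilyloxy)hex-2-en-1-ol
Conditions: NaAlH2(OCH2CH2OMe)2, THF, 0 → 23 °C; aq. potassium sodium tartrate
Reagents that add atoms: none
Why: Hydroxyl-directed trans-hydroalumination of a propargylic alcohol, which after protonolysis should give only the E-allylic alcohol and leaves the silyl ether untouched.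

Step 9
Reactants: 16 (R,E)-5-(triethylsilyloxy)hex-2-en-1-ol
Product: 17 [(2S,3S)-3-[(R)-2-(triethylsilyloxy)propyl]oxiran-2-yl]methanol
Conditions: Ti(OiPr)4 (10 mol %), L-(+)-diethyl tartrate (12 mol %), tBuOOH, 4 Å MS, CH2Cl2, −20 °C
Reagents that add atoms: tert-butyl hydroperoxide, CC(C)(C)OO
Why: Sharpless asymmetric epoxidation, in which the titanium–L-(+)-tartrate–peroxide complex delivers oxygen to the face of the E-allylic alcohol that gives the (2S,3S)-trans-epoxide under reagent control, independent of the remote C5 centre.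

Step 10
Reactants: 17 [(2S,3S)-3-[(R)-2-(triethylsilyloxy)propyl]oxiran-2-yl]methanol
Product: 18 (2R,3S)-3-[(R)-2-(triethylsilyloxy)propyl]oxirane-2-carbaldehyde
Conditions: SO3·pyridine, DMSO, Et3N, CH2Cl2, 0 °C
Reagents that add atoms: none
Why: Parikh–Doering oxidation, a non-acidic activated-DMSO oxidation that should give the epoxy aldehyde without opening the epoxide (the descriptor at the aldehyde-bearing carbon changes only by priority rules).

Step 11
Reactants: 18 (2R,3S)-3-[(R)-2-(triethylsilyloxy)propyl]oxirane-2-carbaldehyde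
Product: 19 triethyl{[(R)-1-[(2S,3S)-3-[(E)-2-iodovinyl]oxiran-2-yl]propan-2-yl]oxy}silane
Conditions: CrCl2 (6 equiv), CHI3 (2 equiv), THF, 0 °C, dark
Reagents that add atoms: iodoform, IC(I)I
Why: Takai iodo-olefination, in which the gem-dichromium carbenoid from iodoform and divalent chromium should convert the aldehyde into the E-alkenyl iodide with the epoxide and silyl ether intact.

Step 12
Reactants: 19 triethyl{[(R)-1-[(2S,3S)-3-[(E)-2-iodovinyl]oxiran-2-yl]propan-2-yl]oxy}silane
Product: 20 (R)-1-[(2S,3S)-3-[(E)-2-iodovinyl]oxiran-2-yl]propan-2-ol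
Conditions: Bu4NF/AcOH (1:1), THF, 0 °C; NaHCO3 wash, Et3N-deactivated silica
Reagents that add atoms: none
Why: Buffered fluoride cleavage of the triethylsilyl ether, mild enough to keep the alkenyl iodide and vinyl epoxide, provided that acid is excluded afterwards so that the uncatalysed invertive opening by the C5 hydroxyl (which would give the 2,3-trans ring) does not start.

Step 13
Reactants: 11 (E)-5-chloro-3-[2-(4,4,5,5-tetramethyl-1,3,2-dioxaborolan-2-yl)vinyl]-6,8-bis(triisopropylsilyloxy)-1H-isochromen-1-one; 20 (R)-1-[(2S,3S)-3-[(E)-2-iodovinyl]oxiran-2-yl]propan-2-ol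
Product: 22 5-chloro-3-[(1E,3E)-4-[(2S,3S,5R)-3-hydroxy-5-methyltetrahydrofuran-2-yl]buta-1,3-dien-1-yl]-6,8-bis(triisopropylsilyloxy)-1H-isochromen-1-one, via dienyl epoxide 21 (not isolated)
Conditions: 11 (1.0 equiv), 20 (1.1 equiv), Pd(PPh3)4 (5 mol %), 2 M aq. K3PO4 (3 equiv), degassed THF, 23 → 40 °C, dark
Reagents that add atoms: none
Why: Proposed new method: Pd(PPh3)4 should insert into the C–I bond of 20, transmetalate with the phosphate-activated boronate 11 and reductively eliminate to form C2'–C3' of dienyl epoxide 21, after which the returned zerovalent palladium ionises the allylic C2–O bond of the epoxide anti to oxygen to a syn,syn π-allyl complex bearing the C3 alkoxide, and the C5 oxygen attacks the near allyl terminus anti to the metal. The closest known reaction types are the Suzuki–Miyaura coupling of alkenyl iodides with alkenyl boronates and the retentive cyclisation of hydroxy vinyl epoxides under zerovalent palladium to cis-2-alkenyl-3-hydroxy oxacycles; what is untested is running both with one catalyst charge in one flask. The tetrahydrofuran closes in a 5-exo mode on the allyl unit (5-endo if counted against the former epoxide), and the epoxide opens in the same event to free the C3 hydroxyl. C2 is the only centre that is re-formed and is controlled by the (2S,3S)-trans-epoxide through double inversion (net retention), which places the dienyl group cis to the C3 hydroxyl and the C5 methyl, while C3 and C5 are not touched. The step needs attack at the proximal rather than a distal allyl terminus, retention of both E alkenes and no uncatalysed invertive opening; the three-atom tether between the C5 oxygen and C2, the stereoretentive coupling together with the syn,syn-allyl geometry, and the basic acid-free medium should secure these in turn. Either order of the two palladium events should converge on 22, because the alkenyl iodide survives ring closure and the epoxide survives coupling.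

Step 14
Reactants: 22 5-chloro-3-[(1E,3E)-4-[(2S,3S,5R)-3-hydroxy-5-methyltetrahydrofuran-2-yl]buta-1,3-dien-1-yl]-6,8-bis(triisopropylsilyloxy)-1H-isochromen-1-one
Product: 23 5-chloro-6,8-dihydroxy-3-[(1E,3E)-4-[(2S,3S,5R)-3-hydroxy-5-methyltetrahydrofuran-2-yl]buta-1,3-dien-1-yl]-1H-isochromen-1-one (CNP0086741.3)
Conditions: Bu4NF/AcOH (1:1, 3 equiv), THF, 0 °C; pH 7 phosphate buffer work-up
Reagents that add atoms: none
Why: Fluoride cleavage of the two aryl silyl ethers (phenoxide leaving groups) under buffered near-neutral conditions, which should spare the lactone, the diene and the acid-sensitive dienylic C2–O1 ether.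

**Compound list**

1 | 5-chloro-2,4-dihydroxybenzoic acid | OC(=O)c1cc(Cl)c(O)cc1O | starting material
2 | triisopropylsilyl 5-chloro-2,4-bis(triisopropylsilyloxy)benzoate | CC(C)[Si](C(C)C)(C(C)C)OC(=O)c1cc(Cl)c(O[Si](C(C)C)(C(C)C)C(C)C)cc1O[Si](C(C)C)(C(C)C)C(C)C | intermediate
3 | 5-chloro-2,4-bis(triisopropylsilyloxy)benzoic acid | OC(=O)c1cc(Cl)c(O[Si](C(C)C)(C(C)C)C(C)C)cc1O[Si](C(C)C)(C(C)C)C(C)C | intermediate
4 | ethyl diethoxyacetate | CCOC(=O)C(OCC)OCC | starting material
5 | trimethylsulfoxonium iodide | C[S+](C)(C)=O.[I-] | starting material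
6 | dimethylsulfoxonium methylide | C=S(C)(C)=O | intermediate
7 | 1-[dimethyl(oxo)-λ6-sulfanylidene]-3,3-diethoxypropan-2-one | CCOC(OCC)C(=O)C=S(C)(C)=O | intermediate
8 | 3-chloro-2-(3,3-diethoxy-2-oxopropyl)-4,6-bis(triisopropylsilyloxy)benzoic acid | CCOC(OCC)C(=O)Cc1c(Cl)c(O[Si](C(C)C)(C(C)C)C(C)C)cc(O[Si](C(C)C)(C(C)C)C(C)C)c1C(O)=O | intermediate
9 | 5-chloro-3-(diethoxymethyl)-6,8-bis(triisopropylsilyloxy)-1H-isochromen-1-one | CCOC(OCC)c1cc2c(Cl)c(O[Si](C(C)C)(C(C)C)C(C)C)cc(O[Si](C(C)C)(C(C)C)C(C)C)c2c(=O)o1 | intermediate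
10 | 5-chloro-1-oxo-6,8-bis(triisopropylsilyloxy)-1H-isochromene-3-carbaldehyde | O=Cc1cc2c(Cl)c(O[Si](C(C)C)(C(C)C)C(C)C)cc(O[Si](C(C)C)(C(C)C)C(C)C)c2c(=O)o1 | intermediate
11 | (E)-5-chloro-3-[2-(4,4,5,5-tetramethyl-1,3,2-dioxaborolan-2-yl)vinyl]-6,8-bis(triisopropylsilyloxy)-1H-isochromen-1-one | CC1(C)OB(/C=C/c2cc3c(Cl)c(O[Si](C(C)C)(C(C)C)C(C)C)cc(O[Si](C(C)C)(C(C)C)C(C)C)c3c(=O)o2)OC1(C)C | intermediate
12 | (R)-pent-4-yn-2-ol | C[C@@H](O)CC#C | starting material
13 | (R)-triethyl(pent-4-yn-2-yloxy)silane | C[C@@H](O[Si](CC)(CC)CC)CC#C | intermediate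
14 | [(R)-4-(triethylsilyloxy)pent-1-yn-1-yl]lithium | C[C@@H](O[Si](CC)(CC)CC)CC#C[Li] | intermediate
15 | (R)-5-(triethylsilyloxy)hex-2-yn-1-ol | C[C@@H](O[Si](CC)(CC)CC)CC#CCO | intermediate
16 | (R,E)-5-(triethylsilyloxy)hex-2-en-1-ol | C[C@@H](O[Si](CC)(CC)CC)C/C=C/CO | intermediate
17 | [(2S,3S)-3-[(R)-2-(triethylsilyloxy)propyl]oxiran-2-yl]methanol | C[C@@H](O[Si](CC)(CC)CC)C[C@@H]1O[C@H]1CO | intermediate
18 | (2R,3S)-3-[(R)-2-(triethylsilyloxy)propyl]oxirane-2-carbaldehyde | C[C@@H](O[Si](CC)(CC)CC)C[C@@H]1O[C@H]1C=O | intermediate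
19 | triethyl{[(R)-1-[(2S,3S)-3-[(E)-2-iodovinyl]oxiran-2-yl]propan-2-yl]oxy}silane | C[C@@H](O[Si](CC)(CC)CC)C[C@@H]1O[C@H]1/C=C/I | intermediate
20 | (R)-1-[(2S,3S)-3-[(E)-2-iodovinyl]oxiran-2-yl]propan-2-ol | C[C@@H](O)C[C@@H]1O[C@H]1/C=C/I | intermediate
21 | 5-chloro-3-[(1E,3E)-4-[(2S,3S)-3-[(R)-2-hydroxypropyl]oxiran-2-yl]buta-1,3-dien-1-yl]-6,8-bis(triisopropylsilyloxy)-1H-isochromen-1-one | C[C@@H](O)C[C@@H]1O[C@H]1/C=C/C=C/c2cc3c(Cl)c(O[Si](C(C)C)(C(C)C)C(C)C)cc(O[Si](C(C)C)(C(C)C)C(C)C)c3c(=O)o2 | intermediate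
22 | 5-chloro-3-[(1E,3E)-4-[(2S,3S,5R)-3-hydroxy-5-methyltetrahydrofuran-2-yl]buta-1,3-dien-1-yl]-6,8-bis(triisopropylsilyloxy)-1H-isochromen-1-one | C[C@@H]1C[C@H](O)[C@H](/C=C/C=C/c2cc3c(Cl)c(O[Si](C(C)C)(C(C)C)C(C)C)cc(O[Si](C(C)C)(C(C)C)C(C)C)c3c(=O)o2)O1 | intermediate
23 | 5-chloro-6,8-dihydroxy-3-[(1E,3E)-4-[(2S,3S,5R)-3-hydroxy-5-methyltetrahydrofuran-2-yl]buta-1,3-dien-1-yl]-1H-isochromen-1-one (CNP0086741.3) | C[C@@H]1C[C@H](O)[C@H](/C=C/C=C/c2cc3c(Cl)c(O)cc(O)c3c(=O)o2)O1 | target

**Count and risks**

Total steps: 14. Longest linear sequence: 9 steps (steps 6–14, from 12 to 23). The aromatic branch needs 6 steps from 1 (steps 1, 3, 4, 5, 13, 14), with step 2 as a one-step side branch.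

Steps most likely to fail:

1. Step 13 (the one step beyond known chemistry).
 - What may go wrong: transfer of the alkenyl group from boron to the π-allyl terminus instead of to the alkenylpalladium; β-hydride loss from the π-allyl complex; erosion of the C2 configuration by π–σ–π or palladium–palladium exchange before ring closure.
 - Fallback, known chemistry throughout, setting out from epoxy aldehyde 18 and aldehyde 10 and returning at 22: the two palladium events are separated and the roles of the coupling partners are reversed.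
 - Wittig methylenation of 18 (Ph3PCH3Br, KN(SiMe3)2, THF, −78 → 0 °C) should give triethyl{[(R)-1-[(2S,3S)-3-vinyloxiran-2-yl]propan-2-yl]oxy}silane F1, and buffered Bu4NF/AcOH then frees (R)-1-[(2S,3S)-3-vinyloxiran-2-yl]propan-2-ol F2.
 - Pd(PPh3)4 in THF should cyclise F2 with net retention to (2S,3S,5R)-5-methyl-2-vinyltetrahydrofuran-3-ol F3, and cross-metathesis with vinylboronic acid pinacol ester (second-generation Grubbs catalyst, CH2Cl2, 40 °C) should give (2S,3S,5R)-5-methyl-2-[(E)-2-(4,4,5,5-tetramethyl-1,3,2-dioxaborolan-2-yl)vinyl]tetrahydrofuran-3-ol F4.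
 - In parallel, Takai iodo-olefination of 10 (CHI3, CrCl2, THF) should give (E)-5-chloro-3-(2-iodovinyl)-6,8-bis(triisopropylsilyloxy)-1H-isochromen-1-one F5.
 - Suzuki–Miyaura coupling of F4 with F5 (Pd(PPh3)4, aq. K3PO4, THF) rejoins the route at 22.

2. Step 3.
 - What may go wrong: slow carboxylate-directed metalation at the C–H flanked by chlorine; migration of the ortho silyl group onto the carboxylate; loss of the acetal in the warm protic medium.
 - Fallback, setting out from acid 3 and returning at acetal 9 without transition-metal C–H activation: deprotonation between carboxylate and chlorine with lithium 2,2,6,6-tetramethylpiperidide (THF, −78 °C) and quench with I2 should give 3-chloro-2-iodo-4,6-bis(triisopropylsilyloxy)benzoic acid F6.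
 - Sonogashira coupling of F6 with 3,3-diethoxyprop-1-yne (Pd(PPh3)2Cl2, CuI, Et3N, DMF) should give 3-chloro-2-(3,3-diethoxyprop-1-yn-1-yl)-4,6-bis(triisopropylsilyloxy)benzoic acid F7.
 - The carboxyl of F7 then adds 6-endo across the alkyne, in the same flask or with catalytic AgOTf, to give 9.

3. Step 11.
 - What may go wrong: opening of the epoxide by Lewis-acidic chromium halides and iodide; incomplete E selectivity of the iodo-olefination.
 - Fallback, setting out from 18 and returning at 19 without chromium: Ohira–Bestmann homologation of 18 (dimethyl (1-diazo-2-oxopropyl)phosphonate, K2CO3, MeOH, 0 °C) should give triethyl{[(R)-1-[(2S,3S)-3-ethynyloxiran-2-yl]propan-2-yl]oxy}silane F8.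
 - Hydrozirconation of F8 with Cp2Zr(H)Cl (THF, 0 °C) followed by iodinolysis with I2 should give the E-alkenyl iodide 19 by syn addition and retention at carbon.

Further compounds
F1 | step 13 | triethyl{[(R)-1-[(2S,3S)-3-vinyloxiran-2-yl]propan-2-yl]oxy}silane | C[C@@H](O[Si](CC)(CC)CC)C[C@@H]1O[C@H]1C=C
F2 | step 13 | (R)-1-[(2S,3S)-3-vinyloxiran-2-yl]propan-2-ol | C[C@@H](O)C[C@@H]1O[C@H]1C=C
F3 | step 13 | (2S,3S,5R)-5-methyl-2-vinyltetrahydrofuran-3-ol | C[C@@H]1C[C@H](O)[C@H](C=C)O1
F4 | step 13 | (2S,3S,5R)-5-methyl-2-[(E)-2-(4,4,5,5-tetramethyl-1,3,2-dioxaborolan-2-yl)vinyl]tetrahydrofuran-3-ol | C[C@@H]1C[C@H](O)[C@H](/C=C/B2OC(C)(C)C(C)(C)O2)O1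
F5 | step 13 | (E)-5-chloro-3-(2-iodovinyl)-6,8-bis(triisopropylsilyloxy)-1H-isochromen-1-one | I/C=C/c1cc2c(Cl)c(O[Si](C(C)C)(C(C)C)C(C)C)cc(O[Si](C(C)C)(C(C)C)C(C)C)c2c(=O)o1
F6 | step 3 | 3-chloro-2-iodo-4,6-bis(triisopropylsilyloxy)benzoic acid | OC(=O)c1c(I)c(Cl)c(O[Si](C(C)C)(C(C)C)C(C)C)cc1O[Si](C(C)C)(C(C)C)C(C)C
F7 | step 3 | 3-chloro-2-(3,3-diethoxyprop-1-yn-1-yl)-4,6-bis(triisopropylsilyloxy)benzoic acid | CCOC(OCC)C#Cc1c(Cl)c(O[Si](C(C)C)(C(C)C)C(C)C)cc(O[Si](C(C)C)(C(C)C)C(C)C)c1C(O)=O
F8 | step 11 | triethyl{[(R)-1-[(2S,3S)-3-ethynyloxiran-2-yl]propan-2-yl]oxy}silane | C[C@@H](O[Si](CC)(CC)CC)C[C@@H]1O[C@H]1C#C
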